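**Retrosynthetic overview** (C1 = alkyne CH … C15 = ethyl CH3)
1. C8–Br is installed last by invertive bromination of the C8 allylic alcohol.
2. The (3Z)-enyne comes from Z-selective enyne cross-metathesis on a C6 allyl group; ring A (formed second), its 6E enol ether and the C5–C6 bond come from anti-oxypalladation/allylation of a terminal alkynol.
3. Ring B (formed first) comes from 5-exo opening of a C8–C9 trans-epoxide by the C12 hydroxyl, after a 1,3-syn ketone reduction that sets C10.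
4. The C11–C12 bond comes from an aldol of an epoxy methyl ketone with (S)-2-bromobutanal (sets C12).
5. Absolute stereochemistry comes from two organocatalytic steps on achiral materials: epoxidation of an ynenone (C8, C9) and α-bromination of butanal (C13).

Assumption: the quinidine-derived amine in step 2 and the (S)-prolinol ether in step 3 give the senses drawn; if either is opposite, the pseudo-enantiomeric or mirror-image catalyst is used with no other change.

**Step 1**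
Reactants: 1 3-[tri(propan-2-yl)silyl]prop-2-ynal; 2 1-(triphenyl-λ5-phosphanylidene)propan-2-one
Product: 3 (3E)-6-[tri(propan-2-yl)silyl]hex-3-en-5-yn-2-one
Conditions: CH2Cl2, 23 °C, 12 h
Reagents that add atoms: none
Why: Wittig olefination with a stabilised ylide gives the E-enone selectively.

**Step 2**
Reactants: 3 (3E)-6-[tri(propan-2-yl)silyl]hex-3-en-5-yn-2-one
Product: 5 1-[(2R,3S)-3-{[tri(propan-2-yl)silyl]ethynyl}oxiran-2-yl]ethan-1-one, via hydroperoxy ketone 4 (not isolated)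
Conditions: 9-amino-9-deoxy-epi-quinidine (10 mol %), CF3CO2H (20 mol %), 50% aq. H2O2 (1.5 equiv), 1,4-dioxane, 35 °C; then 1 M NaOH (cat.), THF, 0 °C
Reagents that add atoms: hydrogen peroxide, OO
Why: Proposed new method: iminium-catalysed asymmetric epoxidation of a β-alkynyl enone (ynenone), a substrate class not yet shown for this catalysis; the primary amine condenses with the methyl ketone to an iminium ion, the protonated quinuclidine delivers H2O2 by hydrogen bonding to one face of the β-carbon (C8), 1,6-attack at the alkyne terminus is blocked by the triisopropylsilyl group, and the β-hydroperoxy enamine closes on the O–O bond to give the trans-epoxide, which sets C8 and C9; the closest known reaction is the cinchona-primary-amine-catalysed hydroperoxidation/epoxidation of alkyl- and aryl-substituted enones (asymmetric Weitz–Scheffer type).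

**Step 3**
Reactants: 6 butanal
Product: 7 (2S)-2-bromobutanal (kept as a cold, dried pentane solution and used at once)
Conditions: (S)-2-{bis[3,5-bis(trifluoromethyl)phenyl](trimethylsilyloxy)methyl}pyrrolidine (5 mol %), NBS (1.0 equiv, slow addition), (CF3)2CHOH/CH2Cl2, 0 °C; cold pentane/H2O partition
Reagents that add atoms: N-bromosuccinimide, O=C1CCC(=O)N1Br
Why: Enamine-catalysed α-bromination, in which the diarylprolinol silyl ether shields one face of the E-enamine so that bromine is delivered to the other face, setting C13 as S.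

**Step 4**
Reactants: 5 1-[(2R,3S)-3-{[tri(propan-2-yl)silyl]ethynyl}oxiran-2-yl]ethan-1-one; 7 (2S)-2-bromobutanal
Product: 8 (3R,4S)-4-bromo-3-hydroxy-1-[(2R,3S)-3-{[tri(propan-2-yl)silyl]ethynyl}oxiran-2-yl]hexan-1-one
Conditions: LiN(iPr)2 (1.05 equiv), THF, −78 °C; then 7 (1.3 equiv), −78 °C, 20 min; AcOH quench at −78 °C
Reagents that add atoms: none
Why: Aldol addition of the kinetic lithium methyl-ketone enolate to the α-bromo aldehyde under Cornforth (polar Felkin–Anh) control gives the 1,2-anti bromohydrin, setting C12 as R, and the cold quench prevents epoxide formation from the bromohydrin alkoxide.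

**Step 5**
Reactants: 8 (3R,4S)-4-bromo-3-hydroxy-1-[(2R,3S)-3-{[tri(propan-2-yl)silyl]ethynyl}oxiran-2-yl]hexan-1-one
Product: 10 (1S)-1-[(2R,3S,5R)-5-[(1S)-1-bromopropyl]-3-hydroxyoxolan-2-yl]-3-[tri(propan-2-yl)silyl]prop-2-yn-1-ol, via epoxy diol 9 (not isolated)
Conditions: Et2BOMe (1.1 equiv), THF/MeOH 4:1, −78 °C; NaBH4 (1.2 equiv); AcOH, MeOH co-evaporation; then CSA (10 mol %), CH2Cl2, 0 → 23 °C
Reagents that add atoms: none
Why: Narasaka–Prasad reduction of the boron chelate gives the 1,3-syn diol (C10 S), and acid then drives 5-exo-tet epoxide opening by the C12 hydroxyl at C9 with inversion, forming ring B with the 2,3-cis/2,5-trans pattern and leaving the C8 carbinol.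

**Step 6**
Reactants: 10 (1S)-1-[(2R,3S,5R)-5-[(1S)-1-bromopropyl]-3-hydroxyoxolan-2-yl]-3-[tri(propan-2-yl)silyl]prop-2-yn-1-ol
Product: 11 (1S)-1-[(2R,3S,5R)-5-[(1S)-1-bromopropyl]-3-hydroxyoxolan-2-yl]prop-2-yn-1-ol
Conditions: Bu4NF/AcOH (1:1, 1.5 equiv), THF, 0 → 23 °C
Reagents that add atoms: none
Why: Buffered fluoride protodesilylation of the alkynylsilane touches neither the secondary bromide nor any stereocentre.

**Step 7**
Reactants: 11 (1S)-1-[(2R,3S,5R)-5-[(1S)-1-bromopropyl]-3-hydroxyoxolan-2-yl]prop-2-yn-1-ol; 12 3-bromoprop-1-ene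
Product: 13 (2E,3R,3aS,5R,6aS)-5-[(1S)-1-bromopropyl]-2-(but-3-en-1-ylidene)hexahydrofuro[3,2-b]furan-3-ol
Conditions: PdCl2(MeCN)2 (5 mol %), 12 (5 equiv), methyloxirane (10 equiv), THF, 0 → 23 °C
Reagents that add atoms: none
Why: Wacker-type 5-exo-dig anti-oxypalladation by the ring hydroxyl, insertion of allyl bromide into the vinyl–palladium bond and β-bromide elimination (returning divalent palladium) form ring A, and because O and Pd add anti and the C–C bond forms with retention the allyl group ends trans to oxygen (6E), while methyloxirane traps HBr.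

**Step 8**
Reactants: 14 ethynyltri(propan-2-yl)silane; 15 bromoethene
Product: 16 (but-3-en-1-yn-1-yl)tri(propan-2-yl)silane
Conditions: PdCl2(PPh3)2 (2 mol %), CuI (4 mol %), iPr2NH (1.5 equiv), THF, 0 → 23 °C
Reagents that add atoms: none
Why: Sonogashira coupling of a terminal alkyne with a vinyl bromide.

**Step 9**
Reactants: 13 (2E,3R,3aS,5R,6aS)-5-[(1S)-1-bromopropyl]-2-(but-3-en-1-ylidene)hexahydrofuro[3,2-b]furan-3-ol; 16 (but-3-en-1-yn-1-yl)tri(propan-2-yl)silane
Product: 17 (2E,3R,3aS,5R,6aS)-5-[(1S)-1-bromopropyl]-2-{(3Z)-6-[tri(propan-2-yl)silyl]hex-3-en-5-yn-1-ylidene}hexahydrofuro[3,2-b]furan-3-ol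
Conditions: [1,3-bis(2,4,6-trimethylphenyl)imidazolidin-2-ylidene]dichloro(benzylidene)(tricyclohexylphosphine)ruthenium (second-generation Grubbs catalyst, 10 mol %), 16 (4 equiv), CH2Cl2, 40 °C
Reagents that add atoms: none
Why: Alkene cross-metathesis of the terminal allyl alkene with a silyl-capped 1,3-enyne, a pairing that kinetically favours the Z-enyne, while the trisubstituted enol ether and the hindered silylalkyne stay out of the catalytic cycle.

**Step 10**
Reactants: 17 (2E,3R,3aS,5R,6aS)-5-[(1S)-1-bromopropyl]-2-{(3Z)-6-[tri(propan-2-yl)silyl]hex-3-en-5-yn-1-ylidene}hexahydrofuro[3,2-b]furan-3-ol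
Product: 18 (2E,3R,3aS,5R,6aS)-5-[(1S)-1-bromopropyl]-2-[(3Z)-hex-3-en-5-yn-1-ylidene]hexahydrofuro[3,2-b]furan-3-ol
Conditions: Bu4NF/AcOH (1:1, 1.5 equiv), THF, 0 °C
Reagents that add atoms: none
Why: Buffered fluoride protodesilylation frees the terminal alkyne without isomerising the skipped diene or the enol ether.

**Step 11**
Reactants: 18 (2E,3R,3aS,5R,6aS)-5-[(1S)-1-bromopropyl]-2-[(3Z)-hex-3-en-5-yn-1-ylidene]hexahydrofuro[3,2-b]furan-3-ol
Product: 19 (2E,3S,3aR,5R,6aS)-3-bromo-5-[(1S)-1-bromopropyl]-2-[(3Z)-hex-3-en-5-yn-1-ylidene]hexahydrofuro[3,2-b]furan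
Conditions: CBr4 (1.5 equiv), PPh3 (1.6 equiv), 2,6-di-tert-butylpyridine (2 equiv), CH2Cl2, −20 → 0 °C
Reagents that add atoms: tetrabromomethane, BrC(Br)(Br)Br
Why: Appel reaction, in which the C8 alkoxyphosphonium on the concave face is displaced by bromide from the convex face in an SN2 step with inversion, giving the 8S bromide trans to the ring B oxygen under neutral, buffered conditions.

**Compound list**
1 | 3-[tri(propan-2-yl)silyl]prop-2-ynal | CC(C)[Si](C(C)C)(C(C)C)C#CC=O | starting material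
2 | 1-(triphenyl-λ5-phosphanylidene)propan-2-one | CC(=O)C=P(c1ccccc1)(c1ccccc1)c1ccccc1 | starting material
3 | (3E)-6-[tri(propan-2-yl)silyl]hex-3-en-5-yn-2-one | CC(=O)/C=C/C#C[Si](C(C)C)(C(C)C)C(C)C | intermediate
4 | (4R)-4-hydroperoxy-6-[tri(propan-2-yl)silyl]hex-5-yn-2-one | CC(C)[Si](C(C)C)(C(C)C)C#C[C@H](OO)CC(C)=O | intermediate
5 | 1-[(2R,3S)-3-{[tri(propan-2-yl)silyl]ethynyl}oxiran-2-yl]ethan-1-one | CC(C)[Si](C(C)C)(C(C)C)C#C[C@@H]1O[C@H]1C(C)=O | intermediate
6 | butanal | CCCC=O | starting material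
7 | (2S)-2-bromobutanal | O=C[C@@H](Br)CC | intermediate
8 | (3R,4S)-4-bromo-3-hydroxy-1-[(2R,3S)-3-{[tri(propan-2-yl)silyl]ethynyl}oxiran-2-yl]hexan-1-one | CC(C)[Si](C(C)C)(C(C)C)C#C[C@@H]1O[C@H]1C(=O)C[C@H]([C@@H](Br)CC)O | intermediate
9 | (1S,3R,4S)-4-bromo-1-[(2S,3S)-3-{[tri(propan-2-yl)silyl]ethynyl}oxiran-2-yl]hexane-1,3-diol | CC(C)[Si](C(C)C)(C(C)C)C#C[C@@H]1O[C@H]1[C@@H](O)C[C@H]([C@@H](Br)CC)O | intermediate
10 | (1S)-1-[(2R,3S,5R)-5-[(1S)-1-bromopropyl]-3-hydroxyoxolan-2-yl]-3-[tri(propan-2-yl)silyl]prop-2-yn-1-ol | CC(C)[Si](C(C)C)(C(C)C)C#C[C@H](O)[C@@H]1O[C@@H]([C@@H](Br)CC)C[C@@H]1O | intermediate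
11 | (1S)-1-[(2R,3S,5R)-5-[(1S)-1-bromopropyl]-3-hydroxyoxolan-2-yl]prop-2-yn-1-ol | C#C[C@H](O)[C@@H]1O[C@@H]([C@@H](Br)CC)C[C@@H]1O | intermediate
12 | 3-bromoprop-1-ene | C=CCBr | starting material
13 | (2E,3R,3aS,5R,6aS)-5-[(1S)-1-bromopropyl]-2-(but-3-en-1-ylidene)hexahydrofuro[3,2-b]furan-3-ol | C=CC/C=C1/O[C@H]2C[C@H]([C@@H](Br)CC)O[C@H]2[C@H]1O | intermediate
14 | ethynyltri(propan-2-yl)silane | C#C[Si](C(C)C)(C(C)C)C(C)C | starting material
15 | bromoethene | C=CBr | starting material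
16 | (but-3-en-1-yn-1-yl)tri(propan-2-yl)silane | C=CC#C[Si](C(C)C)(C(C)C)C(C)C | intermediate
17 | (2E,3R,3aS,5R,6aS)-5-[(1S)-1-bromopropyl]-2-{(3Z)-6-[tri(propan-2-yl)silyl]hex-3-en-5-yn-1-ylidene}hexahydrofuro[3,2-b]furan-3-ol | CC(C)[Si](C(C)C)(C(C)C)C#C/C=C\C/C=C1/O[C@H]2C[C@H]([C@@H](Br)CC)O[C@H]2[C@H]1O | intermediate
18 | (2E,3R,3aS,5R,6aS)-5-[(1S)-1-bromopropyl]-2-[(3Z)-hex-3-en-5-yn-1-ylidene]hexahydrofuro[3,2-b]furan-3-ol | C#C/C=C\C/C=C1/O[C@H]2C[C@H]([C@@H](Br)CC)O[C@H]2[C@H]1O | intermediate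
19 | (2E,3S,3aR,5R,6aS)-3-bromo-5-[(1S)-1-bromopropyl]-2-[(3Z)-hex-3-en-5-yn-1-ylidene]hexahydrofuro[3,2-b]furan | C#C/C=C\C/C=C1/O[C@H]2C[C@H]([C@@H](Br)CC)O[C@H]2[C@@H]1Br | target

**Step count and risks**
Total: 11 steps. Longest linear sequence: 9 steps (1, 2, 4, 5, 6, 7, 9, 10, 11); steps 3 and 8 are one-step branches.

Most likely to fail, first: step 2 (the proposed new epoxidation; risks are low conversion of the ynenone iminium, poor enantioselectivity or attack at the alkyne). The fallback uses known chemistry, sets out from 3 and 7 and returns at 10. The lithium enolate of 3 is added to 7 as in step 4 to give (3E,7R,8S)-8-bromo-7-hydroxy-1-[tri(propan-2-yl)silyl]dec-3-en-1-yn-5-one F1. Narasaka–Prasad reduction gives (3E,5S,7R,8S)-8-bromo-1-[tri(propan-2-yl)silyl]dec-3-en-1-yne-5,7-diol F2. Sharpless asymmetric epoxidation of the allylic alcohol (Ti(OiPr)4, L-(+)-diisopropyl tartrate, tBuOOH, 4 Å sieves, CH2Cl2, −20 °C) is the matched case for the 5S carbinol and gives the erythro epoxy diol 9, which is closed with CSA to 10 as in step 5.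

Second: step 7 (competing halopalladation of the alkyne, or acid-induced isomerisation of the 3-hydroxy enol ether). The fallback sets out from 11 and returns at 13. Iodo-etherification (N-iodosuccinimide, NaHCO3, MeCN, 0 °C; anti 5-exo-dig addition) gives (2E,3R,3aS,5R,6aS)-5-[(1S)-1-bromopropyl]-2-(iodomethylidene)hexahydrofuro[3,2-b]furan-3-ol F3. Stille coupling with allyltributylstannane (Pd2(dba)3, AsPh3, CuI, DMF, 23 °C) then replaces iodine by allyl with retention to give 13.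

Third: step 11 (SN2′ attack at C6, or loss of HBr toward a furan, on the enol-ether allylic system). The fallback moves the bromination to the propargylic stage; it sets out from 11 and returns at 19.
- Treatment of 11 with MeC(OMe)3 and pyridinium p-toluenesulfonate, then acetyl bromide (CH2Cl2, 0 °C), opens the cyclic 1,3-acetoxonium ion by bromide at the propargylic carbon with inversion to give (2R,3S,5R)-2-[(1R)-1-bromoprop-2-yn-1-yl]-5-[(1S)-1-bromopropyl]oxolan-3-yl acetate F4.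
- K2CO3 (cat.) in MeOH at 0 °C gives (2R,3S,5R)-2-[(1R)-1-bromoprop-2-yn-1-yl]-5-[(1S)-1-bromopropyl]oxolan-3-ol F5.
- The conditions of step 7 give (2E,3S,3aR,5R,6aS)-3-bromo-5-[(1S)-1-bromopropyl]-2-(but-3-en-1-ylidene)hexahydrofuro[3,2-b]furan F6.
- The conditions of step 9 give (2E,3S,3aR,5R,6aS)-3-bromo-5-[(1S)-1-bromopropyl]-2-{(3Z)-6-[tri(propan-2-yl)silyl]hex-3-en-5-yn-1-ylidene}hexahydrofuro[3,2-b]furan F7.
- Bu4NF/AcOH as in step 10 gives 19.

**Further compounds**
F1 | step 2 | (3E,7R,8S)-8-bromo-7-hydroxy-1-[tri(propan-2-yl)silyl]dec-3-en-1-yn-5-one | CC(C)[Si](C(C)C)(C(C)C)C#C/C=C/C(=O)C[C@H]([C@@H](Br)CC)O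
F2 | step 2 | (3E,5S,7R,8S)-8-bromo-1-[tri(propan-2-yl)silyl]dec-3-en-1-yne-5,7-diol | CC(C)[Si](C(C)C)(C(C)C)C#C/C=C/[C@@H](O)C[C@H]([C@@H](Br)CC)O
F3 | step 7 | (2E,3R,3aS,5R,6aS)-5-[(1S)-1-bromopropyl]-2-(iodomethylidene)hexahydrofuro[3,2-b]furan-3-ol | I/C=C1/O[C@H]2C[C@H]([C@@H](Br)CC)O[C@H]2[C@H]1O
F4 | step 11 | (2R,3S,5R)-2-[(1R)-1-bromoprop-2-yn-1-yl]-5-[(1S)-1-bromopropyl]oxolan-3-yl acetate | C#C[C@@H](Br)[C@@H]1O[C@@H]([C@@H](Br)CC)C[C@@H]1OC(C)=O
F5 | step 11 | (2R,3S,5R)-2-[(1R)-1-bromoprop-2-yn-1-yl]-5-[(1S)-1-bromopropyl]oxolan-3-ol | C#C[C@@H](Br)[C@@H]1O[C@@H]([C@@H](Br)CC)C[C@@H]1O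
F6 | step 11 | (2E,3S,3aR,5R,6aS)-3-bromo-5-[(1S)-1-bromopropyl]-2-(but-3-en-1-ylidene)hexahydrofuro[3,2-b]furan | C=CC/C=C1/O[C@H]2C[C@H]([C@@H](Br)CC)O[C@H]2[C@@H]1Br
F7 | step 11 | (2E,3S,3aR,5R,6aS)-3-bromo-5-[(1S)-1-bromopropyl]-2-{(3Z)-6-[tri(propan-2-yl)silyl]hex-3-en-5-yn-1-ylidene}hexahydrofuro[3,2-b]furan | CC(C)[Si](C(C)C)(C(C)C)C#C/C=C\C/C=C1/O[C@H]2C[C@H]([C@@H](Br)CC)O[C@H]2[C@@H]1Br
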